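**Retrosynthetic overview**
1. The target is the mono-acetate of a meso triol: a cyclopent-3-ene whose quaternary acyl carbinol C1 is flanked by the cis carbinols C2 and C5. The last disconnection is therefore enzymatic mono-hydrolysis of meso diacetate 15, which fixes all three absolute configurations at once.
2. Triol 14 comes from cyclopentenone 11 by enolate hydroxylation at C1 (anti to O5) and 1,2-reduction at C2 (anti to the masked acyl group); the side-chain ketone travels as a dioxolane.
3. Key disconnection: C5–C1 and C3–C2 of the ring, made in one anion-relay [3+2] annulation. The ester enolate of 5 supplies C1 (α-carbon) and C2 (ester carbonyl); (Z)-3-(trimethylsilyl)acrolein 8 supplies C5 (CHO carbon), C4 and C3 (silyl-bearing carbon).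
4. Enabling feature: in the ring, C1 sits α to the oxygenated C2 (an enolate/acyl pair), while O–C5–C4=C3 is a cis-acrolein unit. An alkoxide born on C5 can therefore pass its charge to C3 by 1,4-silyl (Brook) migration across the cis double bond.
5. Ring order: the cyclopentene is the only ring of the target and is closed in step 5; the dioxolane (step 2) is a temporary ring removed in step 8.

Key step: step 5

Remark: ring atoms are numbered as in the target (C1 quaternary carbinol, C2 CH–OH, C3=C4, C5 CH–OAc); 9–13 are racemic, drawn as the enantiomer that maps onto the target, and the C1 epimers of 9–11 are carried as a mixture because C1 is made planar again in step 6.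

**Step 1**
Reactants: 1 tridecanoyl chloride; 2 Meldrum's acid
Product: 4 methyl 3-oxopentadecanoate, via acyl Meldrum's acid 3 (not isolated)
Conditions: pyridine, CH2Cl2, 0 °C → rt; then MeOH, reflux
Reagents that add atoms: methanol, CO
Why: C-acylation of Meldrum's acid, then methanolysis and decarboxylation through the acylketene (Oikawa–Yonemitsu β-keto ester synthesis), should give the C15 β-keto ester; no stereocentre is formed.

**Step 2**
Reactants: 4 methyl 3-oxopentadecanoate
Product: 5 methyl 2-(2-dodecyl-1,3-dioxolan-2-yl)acetate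
Conditions: ethylene glycol, p-TsOH (cat.), toluene, reflux, Dean–Stark
Reagents that add atoms: ethylene glycol, OCCO
Why: Acid-catalysed ketalization with azeotropic removal of water masks the ketone, so the CH2 next to the ester becomes a plain ester-enolate site and the ketone survives the later hydride reduction; no stereocentre is formed.

**Step 3**
Reactants: 6 3-(trimethylsilyl)prop-2-yn-1-ol
Product: 7 (Z)-3-(trimethylsilyl)prop-2-en-1-ol
Conditions: H2 (1 atm), P-2 Ni (Ni(OAc)2, NaBH4), ethylenediamine, EtOH, rt
Reagents that add atoms: none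
Why: Syn semihydrogenation of the silylalkyne on nickel boride (Lindlar-type reduction) delivers both hydrogens to one face and should give the Z-vinylsilane.

**Step 4**
Reactants: 7 (Z)-3-(trimethylsilyl)prop-2-en-1-ol
Product: 8 (Z)-3-(trimethylsilyl)prop-2-enal
Conditions: Dess–Martin periodinane, CH2Cl2, 0 °C; used at once as a cold solution
Reagents that add atoms: none
Why: Dess–Martin oxidation of the allylic alcohol at low temperature should give the enal with the Z geometry intact; the volatile, isomerisation-prone enal is not stored.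

**Step 5**
Reactants: 5 methyl 2-(2-dodecyl-1,3-dioxolan-2-yl)acetate; 8 (Z)-3-(trimethylsilyl)prop-2-enal
Product: 11 rac-(4S*)-5-(2-dodecyl-1,3-dioxolan-2-yl)-4-[(trimethylsilyl)oxy]cyclopent-2-en-1-one, via lithium aldolate 9 (not isolated), via vinyllithium ester 10 (not isolated)
Conditions: LDA, THF, −78 °C; then 8, −78 °C; then HMPA, −78 → −20 °C; NH4Cl (aq)
Reagents that add atoms: none
Why: Proposed new method: the lithium enolate of 5 adds 1,2 to the aldehyde of 8 (aldol, forms C5–C1) to give alkoxide 9; in THF–HMPA the silyl group, held cis to the alkoxide across the Z double bond, should migrate from C3 to O5 ([1,4]-Brook shift, C(sp2)→O) and unmask the Z-vinyllithium 10, which attacks the neighbouring methyl ester (forms C3–C2) and expels methoxide. The closest known reaction types are the anion-relay aldol/Brook/cyclization [3+2] annulations of ketone enolates with silyl-bearing aldehyde linchpins, the Brook-mediated [3+2] annulation of β-silyl acryloylsilanes with enolates, and the alkoxide-triggered 1,4-silyl migration of (Z)-γ-silyl allylic alkoxides to vinyl anions. The cyclopentene ring is closed by 5-exo-trig acylation of the vinyl carbanion at the ester carbonyl (Parham-type cyclization). The one lasting new stereocentre, C5, arises in the aldol without control (racemic, both enantiomers later converge on meso 14), and C1 is epimerisable and is planarised again in step 6. The step needs 1,2- rather than 1,4-addition (lithium ester enolate at −78 °C), an intact Z geometry (only the cis-silyl alkoxide can undergo the shift and only the Z-vinyllithium reaches the ester), and ring closure faster than proton transfer from C1–H, which the intramolecular five-ring acylation and the late addition of HMPA should secure.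

**Step 6**
Reactants: 11 rac-(4S*)-5-(2-dodecyl-1,3-dioxolan-2-yl)-4-[(trimethylsilyl)oxy]cyclopent-2-en-1-one
Product: 12 rac-(4S*,5R*)-5-(2-dodecyl-1,3-dioxolan-2-yl)-5-hydroxy-4-[(trimethylsilyl)oxy]cyclopent-2-en-1-one
Conditions: KHMDS, THF, −78 °C; then 2-(phenylsulfonyl)-3-phenyloxaziridine, −78 °C; NH4Cl (aq)
Reagents that add atoms: 2-(phenylsulfonyl)-3-phenyloxaziridine, O=S(=O)(c1ccccc1)N1OC1c1ccccc1
Why: Kinetic α′-deprotonation gives the cross-conjugated potassium dienolate, which should take oxygen from the N-sulfonyloxaziridine (Davis enolate hydroxylation) on the face opposite the adjacent silyloxy group, so the tertiary hydroxyl at C1 ends up trans to O5 from either C1 epimer of 11.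

**Step 7**
Reactants: 12 rac-(4S*,5R*)-5-(2-dodecyl-1,3-dioxolan-2-yl)-5-hydroxy-4-[(trimethylsilyl)oxy]cyclopent-2-en-1-one
Product: 13 rac-(1R*,4S*,5S*)-5-(2-dodecyl-1,3-dioxolan-2-yl)-4-[(trimethylsilyl)oxy]cyclopent-2-ene-1,5-diol
Conditions: NaBH4, CeCl3·7H2O, MeOH, −78 °C
Reagents that add atoms: none
Why: In this Luche 1,2-reduction the hydride should approach the ring carbonyl from the face of the small tertiary hydroxyl, anti to the bulky dioxolanyl and silyloxy groups, which places the new C2 hydroxyl cis to O5 and trans to the C1 hydroxyl; the ketal keeps the side-chain carbonyl out of reach.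

**Step 8**
Reactants: 13 rac-(1R*,4S*,5S*)-5-(2-dodecyl-1,3-dioxolan-2-yl)-4-[(trimethylsilyl)oxy]cyclopent-2-ene-1,5-diol
Product: 14 meso-1-(1,2,5-trihydroxycyclopent-3-en-1-yl)tridecan-1-one (2R,5S; the 2- and 5-OH cis to each other and trans to the 1-OH)
Conditions: 1 M HCl (aq), THF, rt
Reagents that add atoms: water, O
Why: Acid hydrolysis of the dioxolane and of the silyl ether should free the ketone and the second carbinol without touching a stereocentre; the product is meso, so both enantiomers of 13 give the same compound.

**Step 9**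
Reactants: 14 meso-1-(1,2,5-trihydroxycyclopent-3-en-1-yl)tridecan-1-one
Product: 15 meso-(1R,3S)-2-hydroxy-2-tridecanoylcyclopent-4-ene-1,3-diyl diacetate
Conditions: Ac2O, pyridine, CH2Cl2, 0 °C → rt
Reagents that add atoms: acetic anhydride, CC(=O)OC(C)=O
Why: Acetylation of the two secondary hydroxyls with Ac2O/pyridine should leave the hindered tertiary α-ketol hydroxyl free and give the meso diacetate.

**Step 10**
Reactants: 15 meso-(1R,3S)-2-hydroxy-2-tridecanoylcyclopent-4-ene-1,3-diyl diacetate
Product: 16 (1S,4R,5S)-4,5-dihydroxy-5-tridecanoylcyclopent-2-en-1-yl acetate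
Conditions: Candida antarctica lipase B (immobilised), phosphate buffer pH 7, acetone co-solvent, rt; stopped at mono-hydrolysis
Reagents that add atoms: none
Why: In this enzymatic desymmetrization of a meso diacetate the lipase should, by the Kazlauskas rule with the quaternary ring carbon as the large substituent, cleave the acetate on the (R)-carbinol and keep the one on the (S)-carbinol, which sets the absolute configuration of all three stereocentres in one event.

**Compound list**
1 | tridecanoyl chloride | CCCCCCCCCCCCC(Cl)=O | starting material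
2 | Meldrum's acid (2,2-dimethyl-1,3-dioxane-4,6-dione) | CC1(C)OC(=O)CC(=O)O1 | starting material
3 | 5-(1-hydroxytridecylidene)-2,2-dimethyl-1,3-dioxane-4,6-dione | CCCCCCCCCCCCC(O)=C1C(=O)OC(C)(C)OC1=O | intermediate
4 | methyl 3-oxopentadecanoate | CCCCCCCCCCCCC(=O)CC(=O)OC | intermediate
5 | methyl 2-(2-dodecyl-1,3-dioxolan-2-yl)acetate | CCCCCCCCCCCCC1(CC(=O)OC)OCCO1 | intermediate
6 | 3-(trimethylsilyl)prop-2-yn-1-ol | C[Si](C)(C)C#CCO | starting material
7 | (Z)-3-(trimethylsilyl)prop-2-en-1-ol | C[Si](C)(C)/C=C\CO | intermediate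
8 | (Z)-3-(trimethylsilyl)prop-2-enal | C[Si](C)(C)/C=C\C=O | intermediate
9 | lithium (Z)-2-(2-dodecyl-1,3-dioxolan-2-yl)-1-methoxy-1-oxo-5-(trimethylsilyl)pent-4-en-3-olate (racemic, C2 epimers) | COC(=O)C(C1(CCCCCCCCCCCC)OCCO1)[C@@H]([O-])/C=C\[Si](C)(C)C.[Li+] | intermediate
10 | methyl (Z)-2-(2-dodecyl-1,3-dioxolan-2-yl)-5-lithio-3-[(trimethylsilyl)oxy]pent-4-enoate (racemic, C2 epimers) | COC(=O)C(C1(CCCCCCCCCCCC)OCCO1)[C@@H](O[Si](C)(C)C)/C=C\[Li] | intermediate
11 | rac-(4S*)-5-(2-dodecyl-1,3-dioxolan-2-yl)-4-[(trimethylsilyl)oxy]cyclopent-2-en-1-one (C5 epimers) | O=C1C=C[C@H](O[Si](C)(C)C)C1C2(CCCCCCCCCCCC)OCCO2 | intermediate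
12 | rac-(4S*,5R*)-5-(2-dodecyl-1,3-dioxolan-2-yl)-5-hydroxy-4-[(trimethylsilyl)oxy]cyclopent-2-en-1-one (5-OH trans to 4-OSiMe3) | O=C1C=C[C@H](O[Si](C)(C)C)[C@]1(O)C2(CCCCCCCCCCCC)OCCO2 | intermediate
13 | rac-(1R*,4S*,5S*)-5-(2-dodecyl-1,3-dioxolan-2-yl)-4-[(trimethylsilyl)oxy]cyclopent-2-ene-1,5-diol (1-OH cis to 4-OSiMe3, both trans to 5-OH) | O[C@@H]1C=C[C@H](O[Si](C)(C)C)[C@]1(O)C2(CCCCCCCCCCCC)OCCO2 | intermediate
14 | meso-1-(1,2,5-trihydroxycyclopent-3-en-1-yl)tridecan-1-one (2R,5S; 2-OH and 5-OH cis, trans to 1-OH) | CCCCCCCCCCCCC(=O)[C@]1(O)[C@H](O)C=C[C@@H]1O | intermediate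
15 | meso-(1R,3S)-2-hydroxy-2-tridecanoylcyclopent-4-ene-1,3-diyl diacetate | CCCCCCCCCCCCC(=O)[C@]1(O)[C@H](OC(C)=O)C=C[C@@H]1OC(C)=O | intermediate
16 | (1S,4R,5S)-4,5-dihydroxy-5-tridecanoylcyclopent-2-en-1-yl acetate | CCCCCCCCCCCCC(=O)[C@]1(O)[C@H](O)C=C[C@@H]1OC(C)=O | target

**Totals**
Total step count: 10. Longest linear sequence: 8 steps (1, 2, 5, 6, 7, 8, 9, 10).

**Steps most likely to fail**

Step 5 (Proposed new method). The cascade may stall after the aldol or after the silyl shift: the vinyl anion can be quenched by proton transfer from C1–H, 8 can isomerise from Z to E before it reacts, or the silyl migration may be incomplete. The fallback uses known chemistry, sets out from 5 and returns at 11, and makes the two bonds in two stages. Commercial ethyl (Z)-3-iodoacrylate is reduced (DIBAL-H, CH2Cl2, −78 °C) to (Z)-3-iodoprop-2-enal F1. The LDA aldol of 5 with F1 gives methyl (Z)-2-(2-dodecyl-1,3-dioxolan-2-yl)-3-hydroxy-5-iodopent-4-enoate F2 (forms C5–C1). Silylation (TMSCl, imidazole) gives methyl (Z)-2-(2-dodecyl-1,3-dioxolan-2-yl)-5-iodo-3-[(trimethylsilyl)oxy]pent-4-enoate F3. Iodine–lithium exchange (t-BuLi, THF, −78 °C) then generates the same vinyllithium 10 directly, which closes to 11 by Parham-type intramolecular acylation (forms C3–C2).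

Step 6. The enolate may be formed at the γ-position or lose a β-alkoxy group (ring-opening of the dioxolane) before oxygen transfer. The fallback sets out from 11 and returns at 14, and brings in the tertiary hydroxyl by dihydroxylation instead of enolate oxidation. The dioxolane is opened to the conjugated exocyclic enol ether 5-{1-[2-(trimethylsilyloxy)ethoxy]tridecylidene}-4-[(trimethylsilyl)oxy]cyclopent-2-en-1-one F4 (TMSOTf, i-Pr2NEt, CH2Cl2, ketal-to-enol-ether conversion). The ring ketone is reduced (DIBAL-H, −78 °C, hydride anti to the silyloxy group) to the allylic alcohol 5-{1-[2-(trimethylsilyloxy)ethoxy]tridecylidene}-4-[(trimethylsilyl)oxy]cyclopent-2-en-1-ol F5. OsO4/NMO should then dihydroxylate the electron-rich enol ether anti to both allylic oxygens; collapse of the hemiketal and a mildly acidic aqueous work-up give 14. This path also avoids the acidic ketal cleavage of step 8.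

Step 10. Hydrolysis at carbinols that flank a quaternary carbon may be slow, may go on to the triol, or may show the opposite group preference. The fallback sets out from 14 and returns at 16 (no new compound, F0): acylative desymmetrization of the triol with a small-molecule chiral acyl-transfer catalyst (a planar-chiral DMAP-type or isothiourea catalyst, Ac2O, Et3N, low temperature), whose enantiomer is chosen so that the (S)-carbinol is acetylated.

**Further compounds**
F1 | step 5 | (Z)-3-iodoprop-2-enal | I/C=C\C=O
F2 | step 5 | methyl (Z)-2-(2-dodecyl-1,3-dioxolan-2-yl)-3-hydroxy-5-iodopent-4-enoate (racemic, C2 epimers) | COC(=O)C(C1(CCCCCCCCCCCC)OCCO1)[C@@H](O)/C=C\I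
F3 | step 5 | methyl (Z)-2-(2-dodecyl-1,3-dioxolan-2-yl)-5-iodo-3-[(trimethylsilyl)oxy]pent-4-enoate (racemic, C2 epimers) | COC(=O)C(C1(CCCCCCCCCCCC)OCCO1)[C@@H](O[Si](C)(C)C)/C=C\I
F4 | step 6 | rac-5-{1-[2-(trimethylsilyloxy)ethoxy]tridecylidene}-4-[(trimethylsilyl)oxy]cyclopent-2-en-1-one | O=C1C=C[C@H](O[Si](C)(C)C)C1=C(CCCCCCCCCCCC)OCCO[Si](C)(C)C
F5 | step 6 | rac-5-{1-[2-(trimethylsilyloxy)ethoxy]tridecylidene}-4-[(trimethylsilyl)oxy]cyclopent-2-en-1-ol (1-OH cis to 4-OSiMe3) | O[C@@H]1C=C[C@H](O[Si](C)(C)C)C1=C(CCCCCCCCCCCC)OCCO[Si](C)(C)C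
F0 | step 10 | none | none
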